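**Retrosynthetic overview**
1. Target 19 ⇐ tri-O-benzyl flavone 18 by one hydrogenolysis. Ring C (the pyranone) is the only ring built and is closed last from chalcone 15; ring A, ring B and the hydroxyphenyl ring are bought.
2. Chalcone 15 ⇐ Claisen–Schmidt union of ring-A acetophenone 14 with ring-B aldehyde 12, which already carries the complete (7''S,8''S) side chain.
3. C9'' CH2OH ⇐ vinyl group (ozonolysis/reduction). Key C7''–C8'' bond ⇐ aldehyde 4 + the metalated allyl ether 3, in which the oxygen-bearing carbon C8'' is the carbanion, delivered as a (Z)-γ-aryloxyallyl-diisopinocampheylborane; both stereocentres are set in this one step.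
4. 3 ⇐ syringaldehyde 1 by O-allylation and acetalisation (a temporary dioxolane ring).

Assumption: the given SMILES is taken as authoritative; it is the threo isomer, with C7'' the benzylic carbinol carbon and C8'' the aryloxy-bearing carbon, both S.

**Step 1**
Reactants: 1 syringaldehyde (4-hydroxy-3,5-dimethoxybenzaldehyde)
Product: 2 3,5-dimethoxy-4-(prop-2-en-1-yloxy)benzaldehyde
Conditions: allyl bromide, K2CO3, DMF, 60 °C
Reagents that add atoms: allyl bromide C=CCBr
Why: Williamson O-allylation of the acidic, para-formyl-activated phenoxide with an unhindered allylic bromide (SN2); no stereocentre is involved.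

**Step 2**
Reactants: 2 3,5-dimethoxy-4-(prop-2-en-1-yloxy)benzaldehyde
Product: 3 2-[3,5-dimethoxy-4-(prop-2-en-1-yloxy)phenyl]-1,3-dioxolane
Conditions: ethylene glycol, TsOH·H2O (cat.), toluene, reflux, Dean–Stark
Reagents that add atoms: ethylene glycol OCCO
Why: Acid-catalysed acetalisation with azeotropic water removal masks the aldehyde against sec-BuLi and NaBH4 as a dioxolane that tolerates strong base and low-temperature BF3, and the ortho-blocked allyl aryl ether cannot undergo Claisen rearrangement at 110 °C.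

**Step 3**
Reactants: 3 2-[3,5-dimethoxy-4-(prop-2-en-1-yloxy)phenyl]-1,3-dioxolane; 4 4-(benzyloxy)benzaldehyde
Product: 9 (1S,2S)-1-[4-(benzyloxy)phenyl]-2-[4-(1,3-dioxolan-2-yl)-2,6-dimethoxyphenoxy]but-3-en-1-ol, via allyllithium 5 (not isolated), via borate complex 6 (not isolated), via allylborane 7 (not isolated), via borinate ester 8 (not isolated)
Conditions: sec-BuLi (1.05 equiv), THF, −78 °C, 30 min; (+)-Ipc2BOMe (from (−)-α-pinene), −78 °C, 1 h; BF3·OEt2 (1.3 equiv) then 4, −78 °C, 3 h; NaOH, H2O2, 0 °C to rt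
Reagents that add atoms: none
Why: Brown (Z)-γ-alkoxyallylboration in its aryloxy version: sec-BuLi removes an OCH2 proton to give the O-chelated (Z)-allyllithium 5 so that the oxygen-bearing carbon C8'' becomes the nucleophile, boron is placed on the remote terminus (6, then 7 once BF3 strips methoxide), and 7 adds to the re face of 4 through a closed Zimmerman–Traxler chair controlled by the isopinocampheyl groups from (−)-α-pinene, the Z geometry giving the syn (threo) adduct and hence 7''S and 8''S in a single C–C bond formation before NaOH/H2O2 frees 9 from borinate 8.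

**Step 4**
Reactants: 9 (1S,2S)-1-[4-(benzyloxy)phenyl]-2-[4-(1,3-dioxolan-2-yl)-2,6-dimethoxyphenoxy]but-3-en-1-ol
Product: 12 4-{[(1S,2S)-1-[4-(benzyloxy)phenyl]-1,3-dihydroxypropan-2-yl]oxy}-3,5-dimethoxybenzaldehyde, via secondary ozonide 10 (not isolated), via acetal diol 11 (not isolated)
Conditions: O3, CH2Cl2, −78 °C (Sudan Red 7B endpoint); NaBH4, MeOH, −78 to 0 °C; concentrate; 1 M aq HCl/THF (1:4), rt, 1 h
Reagents that add atoms: ozone O=[O+][O-] (oxygen of the new CH2OH); water O (aldehyde oxygen on acetal hydrolysis)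
Why: Criegee ozonolysis of the only C=C bond (far faster than attack on the acetal, benzyl ether or arenes at −78 °C with a dye endpoint) followed by NaBH4 reduction of ozonide 10 turns the vinyl group into the C9'' CH2OH without ever holding a free, epimerisable α-aryloxy aldehyde, and brief dilute aqueous acid then hydrolyses the dioxolane of 11 while leaving the benzylic alcohol and both stereocentres untouched.

**Step 5**
Reactants: 13 2',4',6'-trihydroxyacetophenone
Product: 14 1-[2,4-bis(benzyloxy)-6-hydroxyphenyl]ethan-1-one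
Conditions: benzyl bromide (2.1 equiv), K2CO3 (2.2 equiv), DMF, rt to 60 °C
Reagents that add atoms: benzyl bromide BrCc1ccccc1
Why: Williamson benzylation under carbonate is selective for the 4-hydroxyl and one 2-hydroxyl because the remaining ortho hydroxyl is deactivated by its hydrogen bond to the acetyl carbonyl.

**Step 6**
Reactants: 12 4-{[(1S,2S)-1-[4-(benzyloxy)phenyl]-1,3-dihydroxypropan-2-yl]oxy}-3,5-dimethoxybenzaldehyde; 14 1-[2,4-bis(benzyloxy)-6-hydroxyphenyl]ethan-1-one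
Product: 15 (E)-1-[2,4-bis(benzyloxy)-6-hydroxyphenyl]-3-(4-{[(1S,2S)-1-[4-(benzyloxy)phenyl]-1,3-dihydroxypropan-2-yl]oxy}-3,5-dimethoxyphenyl)prop-2-en-1-one
Conditions: KOH (50% aq), EtOH/THF, rt, 48 h
Reagents that add atoms: none
Why: Claisen–Schmidt aldol condensation of the methyl ketone enolate with the non-enolisable aldehyde gives the E chalcone under thermodynamic control, and the free diol, the benzyl ethers and the two stereocentres (no acidic C–H) are inert to KOH at room temperature.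

**Step 7**
Reactants: 15 (E)-1-[2,4-bis(benzyloxy)-6-hydroxyphenyl]-3-(4-{[(1S,2S)-1-[4-(benzyloxy)phenyl]-1,3-dihydroxypropan-2-yl]oxy}-3,5-dimethoxyphenyl)prop-2-en-1-one
Product: 18 5,7-bis(benzyloxy)-2-(4-{[(1S,2S)-1-[4-(benzyloxy)phenyl]-1,3-dihydroxypropan-2-yl]oxy}-3,5-dimethoxyphenyl)-4H-chromen-4-one, via flavanone 16 (not isolated), via 3-iodoflavanone 17 (not isolated)
Conditions: I2 (1.2 equiv), pyridine, 100 °C, 6–10 h
Reagents that add atoms: none
Why: In hot pyridine the 2'-hydroxychalcone equilibrates by 6-endo oxa-Michael addition with flavanone 16, whose enol is iodinated at C3 (17) and loses HI by base-promoted elimination, which is the iodine–pyridine flavanone dehydrogenation routinely run on flavanone glycosides with free hydroxyls, so the non-acidic medium spares the benzylic and primary alcohols; ring C is formed here and the transient C2 stereocentre disappears.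

**Step 8**
Reactants: 18 5,7-bis(benzyloxy)-2-(4-{[(1S,2S)-1-[4-(benzyloxy)phenyl]-1,3-dihydroxypropan-2-yl]oxy}-3,5-dimethoxyphenyl)-4H-chromen-4-one
Product: 19 (−)-(7''S,8''S)-4'',5,7-trihydroxy-3',5'-dimethoxy-4',8''-oxyflavonolignan-7'',9''-diol
Conditions: H2 (1 atm), 10% Pd/C, THF/MeOH, rt, stopped after uptake of 3 equiv
Reagents that add atoms: none
Why: Catalytic hydrogenolysis cleaves the three aryl benzyl ethers under neutral conditions much faster than it reduces the flavone C2–C3 bond or the C7'' benzylic alcohol, so the target is released with both stereocentres intact.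

**Compound list**
1 | syringaldehyde (4-hydroxy-3,5-dimethoxybenzaldehyde) | COc1cc(C=O)cc(OC)c1O | starting material
2 | 3,5-dimethoxy-4-(prop-2-en-1-yloxy)benzaldehyde | COc1cc(C=O)cc(OC)c1OCC=C | intermediate
3 | 2-[3,5-dimethoxy-4-(prop-2-en-1-yloxy)phenyl]-1,3-dioxolane | COc1cc(C2OCCO2)cc(OC)c1OCC=C | intermediate
4 | 4-(benzyloxy)benzaldehyde | O=Cc1ccc(OCc2ccccc2)cc1 | starting material
5 | allyllithium: (Z)-3-[4-(1,3-dioxolan-2-yl)-2,6-dimethoxyphenoxy]allyllithium (O-chelated) | [Li]C/C=C\Oc1c(OC)cc(C2OCCO2)cc1OC | intermediate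
6 | borate complex: lithium [(Z)-3-aryloxyallyl](methoxy)bis(isopinocampheyl)borate, Ipc from (−)-α-pinene | [Li+].CO[B-](C/C=C\Oc1c(OC)cc(C2OCCO2)cc1OC)([C@H]1C[C@H]2C[C@@H]([C@@H]1C)C2(C)C)[C@H]1C[C@H]2C[C@@H]([C@@H]1C)C2(C)C | intermediate
7 | allylborane: [(Z)-3-[4-(1,3-dioxolan-2-yl)-2,6-dimethoxyphenoxy]allyl]bis(isopinocampheyl)borane | COc1cc(C2OCCO2)cc(OC)c1O/C=C\CB([C@H]1C[C@H]2C[C@@H]([C@@H]1C)C2(C)C)[C@H]1C[C@H]2C[C@@H]([C@@H]1C)C2(C)C | intermediate
8 | borinate ester: O-bis(isopinocampheyl)boryl derivative of 9 | COc1cc(C2OCCO2)cc(OC)c1O[C@@H](C=C)[C@@H](OB([C@H]1C[C@H]2C[C@@H]([C@@H]1C)C2(C)C)[C@H]1C[C@H]2C[C@@H]([C@@H]1C)C2(C)C)c1ccc(OCc2ccccc2)cc1 | intermediate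
9 | (1S,2S)-1-[4-(benzyloxy)phenyl]-2-[4-(1,3-dioxolan-2-yl)-2,6-dimethoxyphenoxy]but-3-en-1-ol | COc1cc(C2OCCO2)cc(OC)c1O[C@@H](C=C)[C@@H](O)c1ccc(OCc2ccccc2)cc1 | intermediate
10 | secondary ozonide: (1S,2R)-1-[4-(benzyloxy)phenyl]-2-[4-(1,3-dioxolan-2-yl)-2,6-dimethoxyphenoxy]-2-(1,2,4-trioxolan-3-yl)ethan-1-ol, trioxolane carbon as epimer mixture | COc1cc(C2OCCO2)cc(OC)c1O[C@@H](C1OCOO1)[C@@H](O)c1ccc(OCc2ccccc2)cc1 | intermediate
11 | acetal diol: (1S,2S)-1-[4-(benzyloxy)phenyl]-2-[4-(1,3-dioxolan-2-yl)-2,6-dimethoxyphenoxy]propane-1,3-diol | COc1cc(C2OCCO2)cc(OC)c1O[C@@H](CO)[C@@H](O)c1ccc(OCc2ccccc2)cc1 | intermediate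
12 | 4-{[(1S,2S)-1-[4-(benzyloxy)phenyl]-1,3-dihydroxypropan-2-yl]oxy}-3,5-dimethoxybenzaldehyde | COc1cc(C=O)cc(OC)c1O[C@@H](CO)[C@@H](O)c1ccc(OCc2ccccc2)cc1 | intermediate
13 | 2',4',6'-trihydroxyacetophenone | CC(=O)c1c(O)cc(O)cc1O | starting material
14 | 1-[2,4-bis(benzyloxy)-6-hydroxyphenyl]ethan-1-one | CC(=O)c1c(O)cc(OCc2ccccc2)cc1OCc1ccccc1 | intermediate
15 | (E)-1-[2,4-bis(benzyloxy)-6-hydroxyphenyl]-3-(4-{[(1S,2S)-1-[4-(benzyloxy)phenyl]-1,3-dihydroxypropan-2-yl]oxy}-3,5-dimethoxyphenyl)prop-2-en-1-one | COc1cc(/C=C/C(=O)c2c(O)cc(OCc3ccccc3)cc2OCc2ccccc2)cc(OC)c1O[C@@H](CO)[C@@H](O)c1ccc(OCc2ccccc2)cc1 | intermediate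
16 | flavanone: 5,7-bis(benzyloxy)-2-(4-{[(1S,2S)-1-[4-(benzyloxy)phenyl]-1,3-dihydroxypropan-2-yl]oxy}-3,5-dimethoxyphenyl)chroman-4-one, C2 epimers | COc1cc(C2CC(=O)c3c(OCc4ccccc4)cc(OCc4ccccc4)cc3O2)cc(OC)c1O[C@@H](CO)[C@@H](O)c1ccc(OCc2ccccc2)cc1 | intermediate
17 | 3-iodoflavanone: 3-iodo derivative of 16, C2/C3 isomer mixture | COc1cc(C2Oc3cc(OCc4ccccc4)cc(OCc4ccccc4)c3C(=O)C2I)cc(OC)c1O[C@@H](CO)[C@@H](O)c1ccc(OCc2ccccc2)cc1 | intermediate
18 | 5,7-bis(benzyloxy)-2-(4-{[(1S,2S)-1-[4-(benzyloxy)phenyl]-1,3-dihydroxypropan-2-yl]oxy}-3,5-dimethoxyphenyl)-4H-chromen-4-one | COc1cc(-c2cc(=O)c3c(OCc4ccccc4)cc(OCc4ccccc4)cc3o2)cc(OC)c1O[C@@H](CO)[C@@H](O)c1ccc(OCc2ccccc2)cc1 | intermediate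
19 | (−)-(7''S,8''S)-4'',5,7-trihydroxy-3',5'-dimethoxy-4',8''-oxyflavonolignan-7'',9''-diol | COc1cc(-c2cc(=O)c3c(O)cc(O)cc3o2)cc(OC)c1O[C@@H](CO)[C@@H](O)c1ccc(O)cc1 | target

**Step count**
Total: 8 steps. Longest linear sequence: 7 steps (steps 1, 2, 3, 4, 6, 7, 8 from syringaldehyde); step 5 is a one-step side branch.

**Steps most likely to fail, with fallbacks**

Step 3 (key step). The doubly ortho-methoxylated aryloxy group is bulkier than the alkoxy groups normally used in this allylboration. Risks are competing ring lithiation next to the dioxolane, BF3 attack on the acetal, and eroded syn selectivity or ee. The fallback sets out from 3 and comes back at 9. The lithiated ether, made as in step 3, is quenched with 2-isopropoxy-4,4,5,5-tetramethyl-1,3,2-dioxaborolane and worked up with aqueous NH4Cl to give the isolable, purifiable 2-{(2Z)-3-[4-(1,3-dioxolan-2-yl)-2,6-dimethoxyphenoxy]prop-2-en-1-yl}-4,4,5,5-tetramethyl-1,3,2-dioxaborolane F1. This boronate is then added to 4 under chiral phosphoric acid catalysis ((R)-TRIP, 5 mol%, toluene, 4 Å MS, −30 °C; the enantiomer that gives re-face allylation of aryl aldehydes), and aqueous work-up gives 9. The change is from a stoichiometric chiral borane with BF3 to an achiral Z-boronate of checked geometry with catalyst-controlled facial selectivity and no Lewis acid.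

Step 4. Ozone may over-oxidise the electron-rich arenes, the benzyl ether or the acetal C–H, and the telescoped acid hydrolysis exposes the benzylic alcohol. The fallback sets out from 9 and comes back at 11. OsO4 (2 mol%) with N-methylmorpholine N-oxide in acetone/H2O dihydroxylates the vinyl group to (1S,2R,3RS)-1-[4-(benzyloxy)phenyl]-2-[4-(1,3-dioxolan-2-yl)-2,6-dimethoxyphenoxy]butane-1,3,4-triol F2. NaIO4 in THF/H2O at 0 °C cleaves it to (2R,3S)-3-[4-(benzyloxy)phenyl]-2-[4-(1,3-dioxolan-2-yl)-2,6-dimethoxyphenoxy]-3-hydroxypropanal F3, which is reduced at once with NaBH4 at 0 °C to 11. Compound 11 is then isolated and hydrolysed with 1 M HCl/THF to 12 as in step 4.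

Step 7. Iodine–pyridine dehydrogenation is established for flavanones, but here it starts from the chalcone, so slow ring closure or ring-A iodination could lower the yield. The fallback sets out from 15 and comes back at 18. 2,2-Dimethoxypropane with pyridinium p-toluenesulfonate in acetone masks the 7'',9''-diol as (E)-1-[2,4-bis(benzyloxy)-6-hydroxyphenyl]-3-(4-{[(4S,5S)-4-[4-(benzyloxy)phenyl]-2,2-dimethyl-1,3-dioxan-5-yl]oxy}-3,5-dimethoxyphenyl)prop-2-en-1-one F4. The standard catalytic oxidative cyclisation (I2 10 mol%, DMSO, 120 °C), now safe for the benzylic position, gives 5,7-bis(benzyloxy)-2-(4-{[(4S,5S)-4-[4-(benzyloxy)phenyl]-2,2-dimethyl-1,3-dioxan-5-yl]oxy}-3,5-dimethoxyphenyl)-4H-chromen-4-one F5. Treatment with 80% aqueous AcOH at 40 °C removes the acetonide and returns 18.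

**Further compounds**
F1 | step 3 | 2-{(2Z)-3-[4-(1,3-dioxolan-2-yl)-2,6-dimethoxyphenoxy]prop-2-en-1-yl}-4,4,5,5-tetramethyl-1,3,2-dioxaborolane | COc1cc(C2OCCO2)cc(OC)c1O/C=C\CB1OC(C)(C)C(C)(C)O1
F2 | step 4 | (1S,2R,3RS)-1-[4-(benzyloxy)phenyl]-2-[4-(1,3-dioxolan-2-yl)-2,6-dimethoxyphenoxy]butane-1,3,4-triol | COc1cc(C2OCCO2)cc(OC)c1O[C@@H](C(O)CO)[C@@H](O)c1ccc(OCc2ccccc2)cc1
F3 | step 4 | (2R,3S)-3-[4-(benzyloxy)phenyl]-2-[4-(1,3-dioxolan-2-yl)-2,6-dimethoxyphenoxy]-3-hydroxypropanal | COc1cc(C2OCCO2)cc(OC)c1O[C@@H](C=O)[C@@H](O)c1ccc(OCc2ccccc2)cc1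
F4 | step 7 | (E)-1-[2,4-bis(benzyloxy)-6-hydroxyphenyl]-3-(4-{[(4S,5S)-4-[4-(benzyloxy)phenyl]-2,2-dimethyl-1,3-dioxan-5-yl]oxy}-3,5-dimethoxyphenyl)prop-2-en-1-one | COc1cc(/C=C/C(=O)c2c(O)cc(OCc3ccccc3)cc2OCc2ccccc2)cc(OC)c1O[C@H]1COC(C)(C)O[C@H]1c1ccc(OCc2ccccc2)cc1
F5 | step 7 | 5,7-bis(benzyloxy)-2-(4-{[(4S,5S)-4-[4-(benzyloxy)phenyl]-2,2-dimethyl-1,3-dioxan-5-yl]oxy}-3,5-dimethoxyphenyl)-4H-chromen-4-one | COc1cc(-c2cc(=O)c3c(OCc4ccccc4)cc(OCc4ccccc4)cc3o2)cc(OC)c1O[C@H]1COC(C)(C)O[C@H]1c1ccc(OCc2ccccc2)cc1
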